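(The data were computed with constants of no real substance, noise included.)

Read at 0.833 d, 2.00 d and 3.00 d, the dawn run shows product forming ever more slowly, and two chemists dispute what the rate follows.

in all of them: substrate 0.40 M

| flask | coupling partner | free catalyst | temperature | remark | time |
|---|---|---|---|---|---|
| autumn | 0.80 equiv (fed, over 10 h) | 0.05 mol% | −22 °C | run made earlier |  |
| dawn | 0.80 equiv (fed, over 10 h) | 0.075 mol% | −6 °C | run made earlier |  |
| violet | 0.800 equiv (fed, over 10 h) | 0.1 mol% | 0 °C |  | 3.0 d |
| green | 0.800 equiv | 0.1 mol% | −30 °C | everything together at the start | 3.0 d |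

- autumn (time / d: product / %, substrate / %): 1.67: 3.7, 96.1; 4.00: 9.3, 91.9; 5.00: 10.1, 90.0; 8.00: 15.9, 84.1
- dawn (time / d: product / %, substrate / %): 0.250: 2.1, 97.8; 0.833: 11.9, 88.3; 1.25: 18.4, 82.1; 2.00: 28.2, 72.7; 3.00: 39.3, 60.8

(standard deviation of a reading: 0.5 percentage points)

1. which one finishes higher in amount of product, in percent of the substrate charged ("neither" within 2 percentage points) (violet / green / neither)
2. amount of product at the end, in percent of the substrate charged, violet
3. amount of product at the end, in percent of the substrate charged, green



The second chemist takes the symmetric case as the zero of the scale: both reagents count alike, and the rate goes with c(substrate)·c(coupling partner). The first lets c(coupling partner) count by itself, with substrate at zero order. Each view predicts a straight line against time: ln c(coupling partner) for the first, ln[c(substrate)/c(coupling partner)] for the second. In dawn, the slope after 2.00 d over the slope before it reads 1.03 for the first and 1.24 for the second, so the first line bends less.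

The first's slope k reads 0.237 d⁻¹ in dawn and 0.0275 d⁻¹ in autumn. Loading and temperature changed together there, so he assumes k proportional to loading and obtains 60.9 kJ mol⁻¹, the apparent activation energy of k at fixed loading. Coupling partner is the limiting reagent, so product climbs toward 80.0 % as partner decays. Violet gets k = 0.577 d⁻¹ and, with the feed counted at half its length, 2.79 d of reaction: 64.0 %. Green, with everything in at the start, gets 0.0211 d⁻¹ and 4.90 %.

The second's slopes, 0.0677 d⁻¹ and 0.00612 d⁻¹, give 69.7 kJ mol⁻¹. They become 0.180 d⁻¹ in violet and 0.00409 d⁻¹ in green, hence 61.2 % and 4.65 %. Green is her ground: with about 95.1 % of the substrate remaining, her extra factor stays near its starting value, and the two differ by 0.25 percentage points, less than the margin. In violet they part by 2.8 points.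

The forecast stands on the first side, slightly above his violet figure, with violet at 65 % (57 % to 72 %) and green at 6 % (2 % to 12 %): “Violet clearly finishes higher.”

The flask gives violet 64.2 % and green 4.99 %.

    free catalyst → spent catalyst A (k = 2.20 × 10⁻⁴ h⁻¹, Ea = 112 kJ mol⁻¹)
    catalyst intermediate B → free catalyst + product (k = 150 h⁻¹, Ea = 72.0 kJ mol⁻¹)
    substrate + catalyst intermediate A ⇌ catalyst intermediate B (K = 1.30 L mol⁻¹, k = 38000 L mol⁻¹ h⁻¹, Ea = 43.0 kJ mol⁻¹, ΔH = −31.0 kJ mol⁻¹)
    catalyst intermediate B → spent catalyst B (k = 0.0410 h⁻¹, Ea = 89.0 kJ mol⁻¹)
    coupling partner + free catalyst → catalyst intermediate A (k = 96.0 L mol⁻¹ h⁻¹, Ea = 62.0 kJ mol⁻¹)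
    (constants at 0 °C)

In violet the first chemist lies 0.2 points from the flask and the second 3 points; in green they lie 0.090 points and 0.34 points away. Now repeat green at −5 °C. The same 60.9 kJ mol⁻¹ and the same loading scaling give k = 0.350 d⁻¹, and over 3.0 d without a feed that means 52.0 %. That flask ends with 47.2 % of its substrate unreacted and 52.7 % as product.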